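**Retrosynthetic overview**

1. Numbering: ring A is C1 (quaternary, bears C12H2OAc), C2H2, C3 (OAc), C4 (OH), C5 (CMe2), C6. C6 is the apex of a nortricyclene cage. Its bridges C7H2, C1 and C11H(OAc) run to the cyclopropane C8–C9–C10 (C8 on C7, C9 on C1, C10 on C11 and bearing CH3).
2. Feature used: C11 is the only oxygenated bridge, and it lies between the apex C6 and the methyl-bearing cyclopropane carbon C10. With C11 as a ketone, C10 is a keto-carbene hung on C6. Cutting C8–C10 and C9–C10 leaves the cyclopentene C1–C6–C7–C8=C9, trans-fused to ring A, with a 2-diazopropanoyl group on C6 on the cyclopentene face that also carries C2.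
3. The precursor is reshaped. C12 is carried as the carbonyl group of a γ-lactone on O3, which ties C12 and O3 to one face of ring A, keeps C9 and C12 distinct and holds C11 axial over the alkene. O4 is a TBS ether. The cyclopentene comes from ring-closing metathesis of a C6 allyl and a C1 vinyl group.
4. C6 (C11 cis to C9) comes from an alkoxyketene [2+2] tethered through the oxygen on C9 onto C6=C7H2, followed by Baeyer–Villiger cleavage of C8–C11. C1 comes from a Conia-ene closure C1–C6 of a malonate-derived lactone. C3 and C4 come from a Sharpless kinetic resolution.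
5. Ring order: oxirane, γ-lactone, ring A, oxolane plus cyclobutanone (both temporary), cyclopentene, then the cyclopropane and both five-membered cage rings in one step. C11 is corrected by inversion and the lactone is reduced at the end.

Key step: step 18

Remark: "up" means the face of ring A that carries C9 and C11; O3, O4, C7 and C12 are "down". Hydride is assumed to reach the cage ketone from the open C7 side, so an inversion at C11 is built into the route.

**Step 1**
Reactants: 1 acrolein; 2 3-chloro-3-methylbut-1-yne
Product: 4 (±)-4,4-dimethylhex-1-en-5-yn-3-ol, via allenylzinc chloride 3 (not isolated)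
Conditions: activated zinc dust, THF, 0 °C to 23 °C; aq. NH4Cl
Reagents that add atoms: none
Why: Barbier propargylation, in which zinc inserts into the tertiary propargylic chloride to give the allenylzinc 3, and 3 adds 1,2 to the aldehyde through a cyclic SE2' transition state at its CMe2 end (as prenylzinc reagents do), so that C4–C5 forms with the gem-dimethyl group next to a free ethynyl group (C6≡C7) and the product is racemic.

**Step 2**
Reactants: 4 (±)-4,4-dimethylhex-1-en-5-yn-3-ol
Product: 5 (1R)-2,2-dimethyl-1-[(2S)-oxiran-2-yl]but-3-yn-1-ol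
Conditions: Ti(OiPr)4, D-(−)-diisopropyl tartrate, t-BuOOH (0.5 equiv), 4 Å molecular sieves, CH2Cl2, −20 °C, stopped near half conversion
Reagents that add atoms: tert-butyl hydroperoxide, CC(C)(C)OO
Why: Sharpless kinetic resolution of a secondary allylic alcohol, in which the (S)-enantiomer of 4 should be epoxidised much faster than its antipode with the D-(−)-tartrate and should give the erythro epoxy alcohol, setting C3 (S) and C4 (R) while the alkyne stays inert.

**Step 3**
Reactants: 5 epoxy alcohol
Product: 6 tert-butyldimethylsilyl ether of 5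
Conditions: TBSOTf, 2,6-lutidine, CH2Cl2, −78 °C to 0 °C
Reagents that add atoms: tert-butyldimethylsilyl trifluoromethanesulfonate, CC(C)(C)[Si](C)(C)OS(=O)(=O)C(F)(F)F
Why: Silylation of a hindered secondary alcohol with a silyl triflate under non-basic conditions, which avoids Payne migration of the epoxide and marks O4 as the one oxygen that is freed last.

**Step 4**
Reactants: 6 silyl ether epoxide; 7 dimethyl malonate
Product: 9 methyl (5S)-5-[(1R)-1-(tert-butyldimethylsilyloxy)-2,2-dimethylbut-3-yn-1-yl]-2-oxooxolane-3-carboxylate (C1 epimers), via malonate adduct alkoxide 8 (not isolated)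
Conditions: NaH, THF, 0 °C; then 6, 65 °C; AcOH quench
Reagents that add atoms: none
Why: SN2 opening of a terminal epoxide by sodiomalonate at C2 (C3 untouched), after which the C3 alkoxide closes the γ-lactone on one ester faster than the silyl group can shift, giving C1, C9 and C12 in one operation.

**Step 5**
Reactants: 9 lactone ester
Product: 10 bridged lactone ester (methyl 4-(tert-butyldimethylsilyloxy)-3,3-dimethyl-2-methylidene-7-oxo-6-oxabicyclo[3.2.1]octane-1-carboxylate; C12–O3 bridge cis to O4)
Conditions: In(OTf)3 (10 mol %), DBU (10 mol %), toluene, 110 °C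
Reagents that add atoms: none
Why: Conia-ene cycloisomerisation (6-exo-dig), in which the indium enolate of the 1,3-dicarbonyl unit adds to the internal carbon C6 of the activated alkyne and closes ring A with a C6=C7H2 group, and because the chain on C3 can reach only the lactone face on which it stands, C1 is set with C12 and O3 on one face of ring A and C9 on the other.

**Step 6**
Reactants: 10 bridged lactone ester
Product: 12 bridged lactone acid (C9 = CO2H), via ring-opened dilithium dicarboxylate 11 (not isolated)
Conditions: LiOH, THF–MeOH–H2O, 40 °C; then 1 M HCl to pH 2, 23 °C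
Reagents that add atoms: lithium hydroxide, [Li+].[OH-]
Why: Saponification of ester and lactone followed by relactonisation, in which only the carboxyl group cis to O3 can close the bridge again on acidification, so C9 (free acid) and C12 (lactone) stay differentiated and C1 keeps its configuration.

**Step 7**
Reactants: 12 bridged lactone acid
Product: 14 bridged lactone alcohol (C9H2OH), via acid chloride 13 (not isolated)
Conditions: (COCl)2, DMF (cat.), CH2Cl2, 0 °C to 23 °C; concentrate; NaBH4, THF–DMF, −20 °C to 0 °C
Reagents that add atoms: none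
Why: Borohydride reduction of an acid chloride to the primary alcohol, which spares the lactone, the silyl ether and the 1,1-disubstituted alkene that borane would attack.

**Step 8**
Reactants: 14 bridged lactone alcohol; 15 bromoacetic acid
Product: 16 alkoxyacetic acid (C9H2–O–CH2CO2H)
Conditions: NaH (3.5 equiv), THF, 0 °C to 65 °C; then 1 M HCl
Reagents that add atoms: none
Why: Williamson ether synthesis with sodium bromoacetate, in which the C9 alkoxide cannot fragment by retro-aldol loss of formaldehyde because the enolate would sit at the bridgehead C1 (Bredt's rule) and the lactone has no α-hydrogen.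

**Step 9**
Reactants: 16 alkoxyacetic acid
Product: 19 tetracyclic cyclobutanone (oxolane C1–C9–O–C11–C6; cyclobutanone C6–C7–C8(=O)–C11), via acid chloride 17 (not isolated), via alkoxyketene 18 (not isolated)
Conditions: (COCl)2, toluene, 23 °C; concentrate; Et3N, toluene (0.005 M), 110 °C, slow addition
Reagents that add atoms: none
Why: Intramolecular [2+2] cycloaddition of an alkoxyketene with a 1,1-disubstituted alkene, in which the electrophilic ketene carbon C8 bonds to the free terminus C7, the oxygen-bearing carbon C11 closes on C6, and the three-atom tether C1–C9–O should give the cis-fused oxolane on the open face opposite to the lactone bridge, so C6 is set with C11 cis and C7 trans to C9.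

**Step 10**
Reactants: 19 tetracyclic cyclobutanone
Product: 20 bis-acetal lactone (C8(=O)–O–C11H–O–C9)
Conditions: m-CPBA, NaHCO3, CH2Cl2, 0 °C to 23 °C
Reagents that add atoms: 3-chloroperoxybenzoic acid, OOC(=O)c1cccc(Cl)c1
Why: Baeyer–Villiger oxidation of a strained cyclobutanone, in which the secondary α-alkoxy carbon C11 migrates in preference to C7H2 with retention, cutting C8–C11 and bringing C11 to the aldehyde oxidation level, with no alkene present at this stage.

**Step 11**
Reactants: 20 bis-acetal lactone
Product: 22 triol (C8H2OH; C9H2OH; C11H2OH; C12 lactone kept), via lactol 21 (not isolated)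
Conditions: i-Bu2AlH (1.1 equiv), CH2Cl2, −78 °C; MeOH; then NaBH4, MeOH–CH2Cl2, 0 °C
Reagents that add atoms: none
Why: Half reduction of a lactone by i-Bu2AlH followed by borohydride reduction, in which the CH2-flanked acylal-type C8 carbonyl group should react before the C12 carbonyl group on the quaternary bridgehead C1, and lactol 21 then unravels (C8 lactol first, C11 hemiacetal second) so that each aldehyde is reduced.

**Step 12**
Reactants: 22 triol
Product: 23 trialdehyde (C8HO; C9HO; C11HO)
Conditions: (COCl)2, DMSO, CH2Cl2, −78 °C; Et3N, −78 °C to 0 °C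
Reagents that add atoms: none
Why: Swern oxidation, which activates all three primary alcohols at once and so avoids lactol and lactone formation between the 1,4-related hydroxyl groups, while C1 and C6 are quaternary and cannot epimerise.

**Step 13**
Reactants: 23 trialdehyde
Product: 24 diene aldehyde (C6 allyl plus C11HO; C1 vinyl)
Conditions: Ph3PCH3Br, KN(SiMe3)2, THF, 0 °C; then 23 (2.1 equiv of ylide), −78 °C to −20 °C
Reagents that add atoms: methyltriphenylphosphonium bromide, C[P+](c1ccccc1)(c1ccccc1)c1ccccc1.[Br-]
Why: Wittig methylenation under steric control, in which the C8 aldehyde on a CH2 group and the C9 aldehyde activated by the neighbouring lactone carbonyl group should react first, while the axial C11 aldehyde wedged between C1 and the C5 gem-dimethyl group is the slowest and should be left with a limited amount of ylide.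

**Step 14**
Reactants: 24 diene aldehyde
Product: 25 tricyclic aldehyde (cyclopentene C1–C6–C7–C8=C9 closed)
Conditions: second-generation Grubbs catalyst (5 mol %), CH2Cl2 (0.005 M), 40 °C
Reagents that add atoms: none
Why: Ring-closing metathesis of the only two alkenes to a cyclopentene, driven by loss of ethene, in which C1 and C6 are already fixed, so the equatorial C7 and C9 arms merely close the trans-fused five-membered ring, and aldehyde, lactone and silyl ether are tolerated.

**Step 15**
Reactants: 25 tricyclic aldehyde; 26 ethylmagnesium bromide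
Product: 27 secondary carbinol (C11 epimers)
Conditions: 26 (1.2 equiv), Et2O–THF, −78 °C; aq. NH4Cl
Reagents that add atoms: none
Why: Grignard addition to a free aldehyde at low temperature, which is much faster than attack on the bridgehead lactone, brings in C10 and its methyl group, and creates a carbinol centre that is erased in the next step.

**Step 16**
Reactants: 27 secondary carbinol
Product: 28 ethyl ketone
Conditions: Dess–Martin periodinane, NaHCO3, CH2Cl2, 23 °C
Reagents that add atoms: none
Why: Dess–Martin oxidation of a hindered secondary alcohol under neutral conditions that leave the alkene, the lactone and the silyl ether untouched.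

**Step 17**
Reactants: 28 ethyl ketone
Product: 30 α-diazo ketone (C6 2-diazopropanoyl; key-step precursor), via trifluoroacetyl ketone 29 (not isolated)
Conditions: LiN(SiMe3)2, THF, −78 °C; CF3CO2CH2CF3; aq. HCl work-up; then MsN3, Et3N, H2O (1 equiv), MeCN, 23 °C
Reagents that add atoms: methanesulfonyl azide, CS(=O)(=O)N=[N+]=[N-]
Why: Detrifluoroacetylative diazo transfer (Regitz type), in which C10H2 is the only enolisable position, its enolate is acylated to the 1,3-diketone 29, and 29 accepts the diazo group with loss of the trifluoroacetyl group.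

**Step 18**
Reactants: 30 α-diazo ketone
Product: 31 cage ketone (C11 ketone; C12–O3 lactone; C4 OTBS; key-step product)
Conditions: Cu(acac)2 (5 mol %), toluene, 110 °C, 30 added over 6 h (final 0.005 M)
Reagents that add atoms: none
Why: The diazo compound reduces Cu(acac)2 to a monovalent copper species, which takes up 30 with loss of N2 to give an electrophilic copper keto-carbenoid at C10, and this adds to C8=C9 in one concerted, asynchronous step that forms C8–C10 and C9–C10. The closest known reaction is the copper-catalysed intramolecular cyclopropanation of cyclopent-3-enyl diazo ketones to tricyclo[2.2.1.0]heptanones. The cyclopropane C8–C9–C10 closes by [2+1] addition, and the same event closes the five-membered rings C6–C7–C8–C10–C11 and C1–C6–C11–C10–C9, each through the three-atom tether C10–C11–C6. C8, C9 and C10 are all fixed by this tether, because the acyl group stands on the cyclopentene face shared with C2, the carbenoid can reach only that face and the methyl group must point away from the cage. The step needs cyclopropanation to outrun the 1,2-hydride shift from the methyl group and C–H insertion (axial C4–H next to OTBS, axial C2–H, C5 methyl groups); copper rather than dirhodium catalysis, slow addition and the unhindered cis-alkene held 1,3 to C6 favour it. The lactone bridge keeps C11 axial above the alkene and places the C12 carbonyl group anti to C11, so a carbonyl ylide cannot form.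

**Step 19**
Reactants: 31 cage ketone
Product: 32 C11 alcohol with the hydroxyl group on the ring A side (C11 epimer of the target)
Conditions: NaBH4, MeOH–THF, 0 °C to 23 °C
Reagents that add atoms: none
Why: Borohydride reduction under steric approach control, in which hydride should reach C11 from the side of the C7 methylene bridge because the other face is covered by C2 and C4 of ring A, so the hydroxyl group should point towards ring A while the lactone and the cyclopropane are left intact.

**Step 20**
Reactants: 32 C11 alcohol
Product: 33 C11 mesylate (used crude)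
Conditions: MsCl, Et3N, CH2Cl2, −20 °C to 0 °C
Reagents that add atoms: methanesulfonyl chloride, CS(=O)(=O)Cl
Why: Mesylation through sulfene, a small electrophile that reaches even a crowded secondary hydroxyl group, with retention at C11.

**Step 21**
Reactants: 33 C11 mesylate
Product: 34 C11 acetate with the acetoxy group on the C7 side (target configuration)
Conditions: CsOAc, 18-crown-6, toluene, 80 °C
Reagents that add atoms: caesium acetate, [Cs+].CC([O-])=O
Why: Substitution of a cyclopropylcarbinyl sulfonate with inversion, in which ionisation is assisted by the adjacent cyclopropane carbon C10 and relieves the crowding under ring A, acetate enters from the open C7 side, and nortricyclyl sulfonates are known to return nortricyclyl esters.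

**Step 22**
Reactants: 34 C11 acetate
Product: 35 triol (C12H2OH; C3 OH; C11 OH; C4 OTBS)
Conditions: LiAlH4, THF, 0 °C to 23 °C
Reagents that add atoms: none
Why: Hydride reduction of the lactone to the C12 primary alcohol and the C3 alcohol, with acyl–oxygen cleavage of the acetate, so no C–O bond at a stereocentre is broken and the silyl ether stays on O4.

**Step 23**
Reactants: 35 triol
Product: 36 triacetate (C3, C11 and C12 acetates; C4 OTBS)
Conditions: Ac2O, pyridine, DMAP (cat.), 23 °C to 40 °C
Reagents that add atoms: acetic anhydride, CC(=O)OC(C)=O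
Why: DMAP-catalysed exhaustive acetylation of the three free hydroxyl groups, which needs no selectivity because O4 has carried its own protecting group since step 3.

**Step 24**
Reactants: 36 triacetate
Product: 37 target CNP0197219.1
Conditions: HF·pyridine, pyridine–THF, 0 °C to 23 °C
Reagents that add atoms: none
Why: Fluoride-mediated desilylation under buffered, weakly acidic conditions that keep the three acetates in place and do not promote acetyl migration from O3 to O4.

**Compound list**

1 | acrolein | C=CC=O | starting material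
2 | 3-chloro-3-methylbut-1-yne | CC(C)(Cl)C#C | starting material
3 | (3-methylbuta-1,2-dien-1-yl)zinc chloride | CC(C)=C=C[Zn]Cl | intermediate
4 | (±)-4,4-dimethylhex-1-en-5-yn-3-ol | C=CC(O)C(C)(C)C#C | intermediate
5 | (1R)-2,2-dimethyl-1-[(2S)-oxiran-2-yl]but-3-yn-1-ol | C#CC(C)(C)[C@@H](O)[C@@H]1CO1 | intermediate
6 | tert-butyldimethylsilyl ether of 5 | C#CC(C)(C)[C@@H](O[Si](C)(C)C(C)(C)C)[C@@H]1CO1 | intermediate
7 | dimethyl malonate | COC(=O)CC(=O)OC | starting material
8 | dimethyl 2-[(2S,3R)-3-(tert-butyldimethylsilyloxy)-2-hydroxy-4,4-dimethylhex-5-yn-1-yl]propanedioate (formed as sodium alkoxide) | COC(=O)C(C[C@H](O)[C@H](O[Si](C)(C)C(C)(C)C)C(C)(C)C#C)C(=O)OC | intermediate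
9 | methyl (5S)-5-[(1R)-1-(tert-butyldimethylsilyloxy)-2,2-dimethylbut-3-yn-1-yl]-2-oxooxolane-3-carboxylate (C1 epimers) | COC(=O)C1C[C@H](OC1=O)[C@H](O[Si](C)(C)C(C)(C)C)C(C)(C)C#C | intermediate
10 | bridged lactone ester (C1 CO2Me, C12–O3 lactone, C6=C7H2, C4 OTBS) | O=C4[C@]1(C(=O)OC)C[C@H](O4)[C@H](O[Si](C)(C)C(C)(C)C)C(C)(C)C1=C | intermediate
11 | ring-opened dilithium dicarboxylate | [Li+].[Li+].[O-]C(=O)C1(C([O-])=O)C[C@H](O)[C@H](O[Si](C)(C)C(C)(C)C)C(C)(C)C1=C | intermediate
12 | bridged lactone acid (C9 CO2H) | O=C4[C@]1(C(=O)O)C[C@H](O4)[C@H](O[Si](C)(C)C(C)(C)C)C(C)(C)C1=C | intermediate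
13 | bridged lactone acid chloride | O=C4[C@]1(C(=O)Cl)C[C@H](O4)[C@H](O[Si](C)(C)C(C)(C)C)C(C)(C)C1=C | intermediate
14 | bridged lactone alcohol (C9H2OH) | O=C4[C@]1(CO)C[C@H](O4)[C@H](O[Si](C)(C)C(C)(C)C)C(C)(C)C1=C | intermediate
15 | bromoacetic acid | OC(=O)CBr | starting material
16 | alkoxyacetic acid (C9H2–O–CH2CO2H) | O=C4[C@]1(COCC(=O)O)C[C@H](O4)[C@H](O[Si](C)(C)C(C)(C)C)C(C)(C)C1=C | intermediate
17 | alkoxyacetyl chloride | O=C4[C@]1(COCC(=O)Cl)C[C@H](O4)[C@H](O[Si](C)(C)C(C)(C)C)C(C)(C)C1=C | intermediate
18 | alkoxyketene | O=C4[C@]1(COC=C=O)C[C@H](O4)[C@H](O[Si](C)(C)C(C)(C)C)C(C)(C)C1=C | intermediate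
19 | tetracyclic cyclobutanone | O=C4[C@]12C[C@H](O4)[C@H](O[Si](C)(C)C(C)(C)C)C(C)(C)[C@]13CC(=O)[C@@H]3OC2 | intermediate
20 | bis-acetal lactone | O=C4[C@]12C[C@H](O4)[C@H](O[Si](C)(C)C(C)(C)C)C(C)(C)[C@]13CC(=O)O[C@@H]3OC2 | intermediate
21 | C8 lactol (anomers) | O=C4[C@]12C[C@H](O4)[C@H](O[Si](C)(C)C(C)(C)C)C(C)(C)[C@]13CC(O)O[C@@H]3OC2 | intermediate
22 | triol (C8, C9, C11 primary alcohols) | O=C4[C@]1(CO)C[C@H](O4)[C@H](O[Si](C)(C)C(C)(C)C)C(C)(C)[C@]1(CO)CCO | intermediate
23 | trialdehyde | O=C4[C@]1(C=O)C[C@H](O4)[C@H](O[Si](C)(C)C(C)(C)C)C(C)(C)[C@]1(C=O)CC=O | intermediate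
24 | diene aldehyde (C6 allyl and formyl, C1 vinyl) | O=C4[C@]1(C=C)C[C@H](O4)[C@H](O[Si](C)(C)C(C)(C)C)C(C)(C)[C@]1(C=O)CC=C | intermediate
25 | tricyclic aldehyde (trans-fused cyclopentene) | O=C4[C@]12C[C@H](O4)[C@H](O[Si](C)(C)C(C)(C)C)C(C)(C)[C@]1(C=O)CC=C2 | intermediate
26 | ethylmagnesium bromide | CC[Mg]Br | starting material
27 | secondary carbinol (C11 epimers) | O=C4[C@]12C[C@H](O4)[C@H](O[Si](C)(C)C(C)(C)C)C(C)(C)[C@]1(C(O)CC)CC=C2 | intermediate
28 | ethyl ketone | O=C4[C@]12C[C@H](O4)[C@H](O[Si](C)(C)C(C)(C)C)C(C)(C)[C@]1(C(=O)CC)CC=C2 | intermediate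
29 | trifluoroacetyl ketone (C10 epimers) | O=C4[C@]12C[C@H](O4)[C@H](O[Si](C)(C)C(C)(C)C)C(C)(C)[C@]1(C(=O)C(C)C(=O)C(F)(F)F)CC=C2 | intermediate
30 | α-diazo ketone, key-step precursor (C12–O3 lactone, C4 OTBS) | O=C4[C@]12C[C@H](O4)[C@H](O[Si](C)(C)C(C)(C)C)C(C)(C)[C@]1(C(=O)C(C)=[N+]=[N-])CC=C2 | intermediate
31 | cage C11 ketone, key-step product (C12–O3 lactone, C4 OTBS) | O=C4[C@]12C[C@H](O4)[C@H](O[Si](C)(C)C(C)(C)C)C(C)(C)[C@]13C[C@@H]1[C@H]2[C@]1(C)C3=O | intermediate
32 | C11 alcohol, hydroxyl on the ring A side | O=C4[C@]12C[C@H](O4)[C@H](O[Si](C)(C)C(C)(C)C)C(C)(C)[C@]13C[C@@H]1[C@H]2[C@]1(C)[C@@H]3O | intermediate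
33 | C11 mesylate | O=C4[C@]12C[C@H](O4)[C@H](O[Si](C)(C)C(C)(C)C)C(C)(C)[C@]13C[C@@H]1[C@H]2[C@]1(C)[C@@H]3OS(C)(=O)=O | intermediate
34 | C11 acetate, acetoxy on the C7 side | O=C4[C@]12C[C@H](O4)[C@H](O[Si](C)(C)C(C)(C)C)C(C)(C)[C@]13C[C@@H]1[C@H]2[C@]1(C)[C@H]3OC(C)=O | intermediate
35 | triol (C3, C11, C12 hydroxyl groups, C4 OTBS) | OC[C@]12C[C@H](O)[C@H](O[Si](C)(C)C(C)(C)C)C(C)(C)[C@]13C[C@@H]1[C@H]2[C@]1(C)[C@H]3O | intermediate
36 | triacetate (C4 OTBS) | CC(=O)OC[C@]12C[C@H](OC(C)=O)[C@H](O[Si](C)(C)C(C)(C)C)C(C)(C)[C@]13C[C@@H]1[C@H]2[C@]1(C)[C@H]3OC(C)=O | intermediate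
37 | CNP0197219.1 | CC(=O)OC[C@]12C[C@H](OC(C)=O)[C@H](O)C(C)(C)[C@]13C[C@@H]1[C@H]2[C@]1(C)[C@H]3OC(C)=O | target

**Step count**

Total step count: 24. Longest linear sequence: 24 steps.

**Steps most likely to fail**

Step 18. The 1,2-hydride shift from the methyl group of the carbenoid, or insertion into the axial C–H bonds of ring A, may outrun addition to C8=C9. The fallback forms the same two bonds by enolate chemistry. It sets out from ethyl ketone 28 and returns at cage ketone 31.
- OsO4 with N-methylmorpholine N-oxide should add to C8=C9 from the face away from the acyl group and give the cis-diol F1.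
- SOCl2 and Et3N give the cyclic sulfite F2, and RuCl3 with NaIO4 gives the cyclic sulfate F3.
- KN(SiMe3)2 (2.2 equiv) in THF forms the C10 enolate. It opens the sulfate from the acyl face at C8 to give the norbornanone sulfate salt F4.
- A second enolisation at C10 displaces the exo sulfate on C9 in a 1,3-elimination that closes the cyclopropane.

Step 9. Ketene dimerisation or a cationic diversion may win, because the closure at C6 joins two crowded carbons. The fallback uses a more electrophilic cumulene. It sets out from acid 16 and returns at cyclobutanone 19.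
- Carbodiimide coupling with pyrrolidine gives the pyrrolidine amide F5.
- Tf2O and 2,4,6-collidine in 1,2-dichloroethane at 80 °C give the keteniminium triflate F6.
- F6 cycloadds through the same tether to the cyclobutaniminium triflate F7.
- Aqueous NaHCO3 hydrolyses F7 to 19.

Step 5. The low enol content of the alkoxycarbonyl lactone and the bridged 6-exo-dig closure may make the cycloisomerisation slower than alkyne hydration or loss of the silyl group. The fallback replaces alkyne activation by cross-coupling. It sets out from lactone ester 9 and returns at bridged lactone ester 10.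
- Haloboration with B-iodo-9-borabicyclo[3.3.1]nonane, followed by protonolysis with AcOH, gives the 2-iodoalkene F8.
- Zerovalent palladium, as Pd(PPh3)4, with Cs2CO3 in THF at 65 °C joins C1 to C6 by intramolecular enolate alkenylation.

**Further compounds**

F1 | step 18 | cis-8,9-diol of 28 (hydroxyl groups opposite to C11) | O=C4[C@]12C[C@H](O4)[C@H](O[Si](C)(C)C(C)(C)C)C(C)(C)[C@]1(C(=O)CC)C[C@H](O)[C@@H]2O
F2 | step 18 | cyclic sulfite of F1 | O=C4[C@]12C[C@H](O4)[C@H](O[Si](C)(C)C(C)(C)C)C(C)(C)[C@]1(C(=O)CC)C[C@H]5[C@@H]2OS(=O)O5
F3 | step 18 | cyclic sulfate of F1 | O=C4[C@]12C[C@H](O4)[C@H](O[Si](C)(C)C(C)(C)C)C(C)(C)[C@]1(C(=O)CC)C[C@H]5[C@@H]2OS(=O)(=O)O5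
F4 | step 18 | potassium C9 sulfate of the C8–C10 bonded norbornanone | O=C4[C@]12C[C@H](O4)[C@H](O[Si](C)(C)C(C)(C)C)C(C)(C)[C@]13C[C@@H](C(C)C3=O)[C@@H]2OS(=O)(=O)[O-].[K+]
F5 | step 9 | pyrrolidine amide of 16 | O=C4[C@]1(COCC(=O)N5CCCC5)C[C@H](O4)[C@H](O[Si](C)(C)C(C)(C)C)C(C)(C)C1=C
F6 | step 9 | keteniminium triflate | O=C4[C@]1(COC=C=[N+]5CCCC5)C[C@H](O4)[C@H](O[Si](C)(C)C(C)(C)C)C(C)(C)C1=C.[O-]S(=O)(=O)C(F)(F)F
F7 | step 9 | cyclobutaniminium triflate | O=C4[C@]12C[C@H](O4)[C@H](O[Si](C)(C)C(C)(C)C)C(C)(C)[C@]13CC(=[N+]5CCCC5)[C@@H]3OC2.[O-]S(=O)(=O)C(F)(F)F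
F8 | step 5 | 2-iodoalkene from 9 | COC(=O)C1C[C@H](OC1=O)[C@H](O[Si](C)(C)C(C)(C)C)C(C)(C)C(I)=C
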